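## Analysis of the target

The target is a biflavanoid joined by the bond from C4 of the upper pyran ring C to C8' of the lower phloroglucinol ring D. The upper unit is a 4',7-dihydroxyflavan (rings A, B, C). The lower unit is (+)-gallocatechin (rings D, E, F).

There are four stereocentres. C2 (S) and C4 (R) carry their aryl groups trans on ring C. C2' (R) and C3' (S) carry ring E and the hydroxyl trans on ring F. The aromatic ring D separates the two pairs, so neither pair can be relayed from the other and each has to be set on its own.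

Sensitive features are the eight phenols (the pyrogallol ring E oxidises readily in base and air), the free secondary alcohol, the two benzylic aryl ether bonds C2–O1 and C2'–O1' (opened and epimerised through benzylic cations in acid), and the doubly benzylic C4–H.

Three things make the synthesis hard. C8' and C6' of ring D both lie between two oxygens and are nearly equivalent. The 2,4-trans arrangement on ring C is not what a reversible, cationic ring closure would favour. Eight hydroxyl groups must be freed at the end without acid.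

The strategy rests on one feature of ring D: the ring F oxygen O1' sits on C8a', the interflavan carbon C4 sits on the neighbouring C8', and C8' is flanked by the C7' oxygen. These are the two adjacent positions at which a 3-alkoxy-substituted aryne takes up a nucleophile and an electrophile. Ring A repeats the pattern in a simpler form: O1 on C8a, next to C8–H, next to the C7 oxygen.

## Retrosynthetic reasoning

**27 ⇐ 26 ⇐ 25 (no skeletal bond cut).** The seven phenols are carried as benzyl ethers and the C3' hydroxyl as a triisopropylsilyl ether. Fluoride takes 25 to 26 and hydrogenolysis takes 26 to 27. The gain is a neutral last step on a polyphenol that tolerates neither acid nor base. The forward reactions must leave the two benzylic ring C–O bonds intact.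

**25 ⇐ 21 (O1–C8a of ring C).** Ring C is opened at the aryl–oxygen bond and not at the benzylic C2–O bond. A closure that forms C2–O would run through a para-alkoxybenzylic carbon, which ionises easily, and would need an orthogonally protected ring A phenol. Cutting O1–C8a leaves C2 as a spectator, so its configuration in 21 is retained. In the forward direction the alkoxide of 21 adds to a ring A aryne, generated by loss of fluoride between C8a and C8 (intermediates 22, 23, 24). This is the reaction type of the key step, used a second time with a proton as the electrophile.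

**21 ⇐ 20 (C2 stereocentre).** The carbinol is traced to ketone 20. A catalyst-controlled reduction has to give the (S) alcohol regardless of the remote C4 centre.

**20 ⇐ 18 + 19 (C4–C4a).** The bond between C4 and ring A is cut so that ring A arrives as the aryl boron reagent 19 and C4 is the β-carbon of enone 18. An ipso aryl transfer has no regiochemical ambiguity on ring A. A chiral rhodium catalyst sets C4, independently of the centres in ring F.

**18 ⇐ 16 + 17 (C3=C4).** An aldol condensation cut gives aldehyde 16, whose formyl carbon is C4, and ketone 17, which brings C2, C3 and ring B. The forward reaction needs only a non-enolisable aldehyde and a methyl ketone.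

**16 ⇐ 11 + 12 (O1'–C8a' and C8'–C4, the key disconnection).** Both bonds to the adjacent ring D carbons C8a' and C8' are cut at once. Fluorine on C8a' and hydrogen on C8' of 11 are the latent aryne. The C2' oxygen is the nucleophile and 12 is the one-carbon electrophile (intermediates 13, 14, 15). Cutting here puts the future C4 on C8' by mechanism, not by a selective substitution of a phloroglucinol ring, and leaves C2' and C3' untouched. The C3' oxygen must be blocked, since a free alkoxide there would close a five-membered ring. The silyl group is triisopropylsilyl and not a smaller one, because a smaller silyl group next to a lithium alkoxide could migrate between the two oxygens and open exactly that five-membered path.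

**11 ⇐ 8 + 9 (C2'–ring E bond).** Because the key step retains C2', the precursor needs the anti (1R,2S) pattern, which a syn-dihydroxylation of an E-alkene does not give directly. The cut between C2' and ring E leads to α-silyloxy aldehyde 8 and the aryl Grignard reagent 10 made from 9. The forward addition must be non-chelation (Felkin–Anh) controlled.

**8 ⇐ 7 ⇐ 6 ⇐ 5 (oxidation level and protecting groups).** The aldehyde comes from primary alcohol 7, freed from trityl ether 6, which is the silyl ether of 5. Each forward step is a standard operation and none touches the C3' centre.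

**5 ⇐ 2 + 3 (C4a'–C4').** The benzylic bond of ring D is cut to aryllithium 4, made from 2, and the terminal epoxide carbon of 3. This takes C3' from the chiral pool and places fluorine and carbon ortho to each other in one operation. 2 is the bis-benzyl ether of 1.

## Alternatives that were turned down

**Alternative 1:** The disconnection is the C3'=C4' double bond of a flav-3-ene form of ring F; the 3'-hydroxyl is added afterwards by hydroboration–oxidation. In the key step the second-generation Grubbs catalyst converts diene A2 into flavene A1. A2 has a vinyl group on C4a' and a 1-arylallyl ether on the C8a' oxygen.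

- For: ring-closing metathesis of such styrene/allyl ether pairs is catalytic, neutral and indifferent to benzyl ethers and to the upper unit. Only C2' has to be made, and C3' is relayed from it (boron to the non-benzylic C3', anti to ring E). On the reliability of the ring closure itself this alternative is stronger than the chosen key step.
- Against: A2 contains an ether carbon that is both allylic and benzylic to the trioxygenated ring E, bound to a phenol oxygen flanked on both sides (C8' with the whole upper unit, C4a' with vinyl). Forming that C2'–O1' bond as a single enantiomer, and keeping it from ionising, is harder than anything in the chosen route. The metathesis also says nothing about C8' versus C6'; the C8'–C4 bond must already exist. After A1, three more operations follow, with only substrate control for C3'.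
- Comparison: the chosen step offers the aryl–oxygen bond and the C8'–C4 bond in one operation, from a precursor whose two stereocentres are fixed and do not react. The price is a strongly basic organolithium step in place of a neutral catalytic one.

**Alternative 2:** The disconnection is C4–C4a and O1–C2 of ring C, grown as a lactol onto a finished lower unit. In the key step a chiral secondary amine converts enal A4 into its iminium ion; phenol A5 alkylates through the carbon ortho to its hydroxyl, and the hydroxyl closes onto the aldehyde to give lactol A3.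

- For: the lower unit could be taken from natural A6 with both stereocentres in place. This is clearly more step-economical than the seven steps the chosen route spends building ring F, and on this point the alternative is stronger. C4 would be set by a metal-free catalyst.
- Against: A4 requires a carbon substituent on C8' of an A6 ether, where C6' competes. The β-aryl group of A4 is a 2,4,6-trioxygenated ring, so the iminium ion is weakly electrophilic and crowded. A5 is only moderately activated and has three nucleophilic carbons; attack para to the hydroxyl cannot lactolise. A3 lacks ring B and the C2 centre, so ring C must be opened by an aryl nucleophile, adjusted in oxidation state and closed again — the ring is made twice.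
- Comparison: the chosen route pays for a de novo lower unit. In return C8' is substituted unambiguously, and ring A enters by ipso transfer from boron with no site question.

**Alternative 3:** The disconnection is O1'–C2' of ring F, closed last. In the key step an orthoester and acid turn the syn (1S,2S)-diol A8 into a dioxolanylium ion; the C8a' phenol displaces the benzylic oxygen at C2' with inversion and gives the 3'-formate A7.

- For: the diol comes from an asymmetric dihydroxylation of an E-1,3-diarylpropene, which sets both ring F centres in one predictable catalytic step. This is a more reliable source of stereochemistry than the Felkin–Anh addition of the chosen route, and on this point the alternative is stronger.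
- Against: the closure runs in acid on the complete skeleton, which holds the acid-labile C2–O1 ether of ring C and the doubly benzylic C4. The reacting carbon C2' carries a 3,4,5-trioxygenated aryl group, so ionisation competes with invertive opening and erodes the trans relationship. A8 needs the C8a' oxygen free and the C5' oxygen benzylated, two ortho oxygens that differ only through the remote C8' substituent. The C8'–C4 bond must again be made on a ring with the C6'/C8' ambiguity.
- Comparison: the chosen step forms the aryl–oxygen bond, so C2' never reacts. It runs in base, and it settles C8' versus C6' in the same operation.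

Key step: step 7

Assumption: the (1S,4S)-diene ligand of step 9 is taken to show on enone 18 the face preference it shows on simple acyclic E-enones, which corresponds to the required arrangement at C4; if the opposite sense is found, the (1R,4R)-ligand is used in the same way.

Assumption: 3, 9, 17 and 19 are purchased.

## Route

Step 1
Reactants: 1 5-fluororesorcinol
Product: 2 1-fluoro-3,5-bis(benzyloxy)benzene
Conditions: BnBr (2.3 equiv), K2CO3, DMF, 60 °C
Reagents that add atoms: benzyl bromide, BrCc1ccccc1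
Why: Williamson etherification of both phenols; the unactivated aryl fluoride is inert to carbonate and benzyl bromide.

Step 2
Reactants: 2 1-fluoro-3,5-bis(benzyloxy)benzene; 3 (S)-trityl glycidyl ether
Product: 5 (2S)-1-[2-fluoro-4,6-bis(benzyloxy)phenyl]-3-(trityloxy)propan-2-ol, via aryllithium 4 (not isolated)
Conditions: n-BuLi, THF, −78 °C; then 3, BF3·OEt2, −78 °C
Reagents that add atoms: none
Why: Directed ortho-lithiation at the C–H flanked by fluorine and a benzyloxy group gives 4, which is kept at −78 °C so that it does not lose lithium fluoride. BF3-promoted opening of the epoxide at its terminal carbon leaves the stereocentre untouched, so the (S) configuration of 3 becomes the (S) carbinol (future C3').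

Step 3
Reactants: 5 (2S)-1-[2-fluoro-4,6-bis(benzyloxy)phenyl]-3-(trityloxy)propan-2-ol
Product: 6 (2S)-1-[2-fluoro-4,6-bis(benzyloxy)phenyl]-2-(triisopropylsilyloxy)-3-(trityloxy)propane
Conditions: TIPSOTf, 2,6-lutidine, CH2Cl2, 0 °C → rt
Reagents that add atoms: triisopropylsilyl trifluoromethanesulfonate, CC(C)[Si](C(C)C)(C(C)C)OS(=O)(=O)C(F)(F)F
Why: Silyl triflate silylation of a hindered secondary alcohol. The bulky, non-chelating triisopropylsilyl group serves the Felkin–Anh addition of step 6 and resists oxygen-to-oxygen migration in the alkoxide of step 7.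

Step 4
Reactants: 6 (2S)-1-[2-fluoro-4,6-bis(benzyloxy)phenyl]-2-(triisopropylsilyloxy)-3-(trityloxy)propane
Product: 7 (2S)-3-[2-fluoro-4,6-bis(benzyloxy)phenyl]-2-(triisopropylsilyloxy)propan-1-ol
Conditions: TsOH·H2O (cat.), MeOH/CH2Cl2, rt
Reagents that add atoms: none
Why: Acid-catalysed methanolysis of the trityl ether through the trityl cation; the secondary triisopropylsilyl ether and the aryl benzyl ethers are stable to these mild conditions.

Step 5
Reactants: 7 (2S)-3-[2-fluoro-4,6-bis(benzyloxy)phenyl]-2-(triisopropylsilyloxy)propan-1-ol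
Product: 8 (2S)-3-[2-fluoro-4,6-bis(benzyloxy)phenyl]-2-(triisopropylsilyloxy)propanal
Conditions: Dess–Martin periodinane, CH2Cl2, 0 °C → rt
Reagents that add atoms: none
Why: Dess–Martin oxidation is non-basic and does not enolise the α-silyloxy aldehyde, which is used at once without purification so that the (S) centre is kept.

Step 6
Reactants: 8 (2S)-3-[2-fluoro-4,6-bis(benzyloxy)phenyl]-2-(triisopropylsilyloxy)propanal; 9 5-bromo-1,2,3-tris(benzyloxy)benzene
Product: 11 (1R,2S)-3-[2-fluoro-4,6-bis(benzyloxy)phenyl]-2-(triisopropylsilyloxy)-1-[3,4,5-tris(benzyloxy)phenyl]propan-1-ol, via Grignard reagent 10 (not isolated)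
Conditions: 9, Mg, THF, 40 °C; then 8, THF, −78 °C
Reagents that add atoms: none
Why: Felkin–Anh addition of an aryl Grignard reagent to an α-silyloxy aldehyde: the bulky silyloxy group cannot chelate and lies anti to the incoming aryl group, which should favour the anti (1R,2S) alcohol. The minor syn epimer is removed by chromatography.

Step 7
Reactants: 11 (1R,2S)-3-[2-fluoro-4,6-bis(benzyloxy)phenyl]-2-(triisopropylsilyloxy)-1-[3,4,5-tris(benzyloxy)phenyl]propan-1-ol; 12 N,N-dimethylformamide
Product: 16 (2R,3S)-5,7-bis(benzyloxy)-2-[3,4,5-tris(benzyloxy)phenyl]-3-(triisopropylsilyloxy)chromane-8-carbaldehyde, via dilithio species 13 (not isolated), via aryne alkoxide 14 (not isolated), via lithioflavan 15 (not isolated)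
Conditions: lithium 2,2,6,6-tetramethylpiperidide (3.5 equiv; from n-BuLi and 2,2,6,6-tetramethylpiperidine), THF, −78 → −20 °C; then 12 (10 equiv), −78 → 0 °C
Reagents that add atoms: none
Why: Tandem aryne etherification–formylation; the closest known reaction type is alkoxide addition to an aryne generated from an ortho-lithiated aryl fluoride, followed by electrophilic quench of the new aryllithium. The amide base first deprotonates the C2' hydroxyl and then the ring D C–H flanked by fluorine and the C7' benzyloxy group to give 13, which on warming loses lithium fluoride to give aryne 14 (C8'≡C8a'). The tethered alkoxide adds to C8a' in a 6-exo-dig closure of ring F (O1'–C8a'), the only mode the three-carbon tether allows, since attack at C8' would be a strained 7-endo closure. The electronic preference agrees: addition at the aryne carbon remote from the C7' oxygen leaves the carbanion on C8' beside that oxygen, where it is inductively stabilised, giving 15. This 2,6-dioxygenated aryllithium persists at low temperature and is formylated by 12, so the carbon that becomes C4 enters at C8' with no C6'/C8' selectivity question (C8'–C4). No stereocentre is formed or broken: the C2'–O and C3'–O bonds are untouched, so the anti (1R,2S) pattern of 11 becomes the 2',3'-trans (2'R,3'S) ring. The step needs lithiation next to fluorine and not between the two benzyloxy groups (that lithiation is reversible and cannot eliminate), alkoxide capture in place of amide addition (secured by the hindered, non-nucleophilic base) and no silyl migration to the alkoxide (secured by the triisopropylsilyl group).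

Step 8
Reactants: 16 (2R,3S)-5,7-bis(benzyloxy)-2-[3,4,5-tris(benzyloxy)phenyl]-3-(triisopropylsilyloxy)chromane-8-carbaldehyde; 17 4-(benzyloxy)acetophenone
Product: 18 (E)-1-[4-(benzyloxy)phenyl]-3-[(2R,3S)-5,7-bis(benzyloxy)-2-(3,4,5-tris(benzyloxy)phenyl)-3-(triisopropylsilyloxy)chroman-8-yl]prop-2-en-1-one
Conditions: KOH, EtOH/THF, rt → 40 °C
Reagents that add atoms: none
Why: Claisen–Schmidt condensation of a non-enolisable aldehyde with a methyl ketone; E1cB dehydration gives the E-enone. Silyl and benzyl ethers and the non-acidic ring F centres are stable to hydroxide at this temperature.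

Step 9
Reactants: 18 (E)-1-[4-(benzyloxy)phenyl]-3-[(2R,3S)-5,7-bis(benzyloxy)-2-(3,4,5-tris(benzyloxy)phenyl)-3-(triisopropylsilyloxy)chroman-8-yl]prop-2-en-1-one; 19 [4-(benzyloxy)-2-fluorophenyl]boronic acid
Product: 20 (3S)-1-[4-(benzyloxy)phenyl]-3-[4-(benzyloxy)-2-fluorophenyl]-3-[(2R,3S)-5,7-bis(benzyloxy)-2-(3,4,5-tris(benzyloxy)phenyl)-3-(triisopropylsilyloxy)chroman-8-yl]propan-1-one
Conditions: [RhCl(C2H4)2]2 (3 mol %), (1S,4S)-2,5-diphenylbicyclo[2.2.2]octa-2,5-diene (6.6 mol %), KOH (0.5 equiv), 19 (3 equiv), 1,4-dioxane/H2O, 40 °C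
Reagents that add atoms: none
Why: Hayashi–Miyaura 1,4-addition: the arylrhodium species formed by transmetalation inserts the enone, and the chiral diene selects the enone face, setting the C4 centre under catalyst control with the remote ring F centres as spectators. The small ortho fluorine is tolerated and is inert to monovalent rhodium. The descriptor is 3S here only because fluorine raises the priority of the ring A aryl group; the spatial arrangement is that of (4R) in the target.

Step 10
Reactants: 20 (3S)-1-[4-(benzyloxy)phenyl]-3-[4-(benzyloxy)-2-fluorophenyl]-3-[(2R,3S)-5,7-bis(benzyloxy)-2-(3,4,5-tris(benzyloxy)phenyl)-3-(triisopropylsilyloxy)chroman-8-yl]propan-1-one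
Product: 21 (1S,3S)-1-[4-(benzyloxy)phenyl]-3-[4-(benzyloxy)-2-fluorophenyl]-3-[(2R,3S)-5,7-bis(benzyloxy)-2-(3,4,5-tris(benzyloxy)phenyl)-3-(triisopropylsilyloxy)chroman-8-yl]propan-1-ol
Conditions: (R)-2-methyl-CBS-oxazaborolidine (0.3 equiv), BH3·SMe2, THF, −20 °C; then MeOH
Reagents that add atoms: none
Why: Corey–Bakshi–Shibata reduction of an aryl alkyl ketone: with the aryl group as the large substituent the (R)-catalyst delivers hydride to give the (S) carbinol. Control is by the catalyst, the C3 centre being too remote to direct.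

Step 11
Reactants: 21 (1S,3S)-1-[4-(benzyloxy)phenyl]-3-[4-(benzyloxy)-2-fluorophenyl]-3-[(2R,3S)-5,7-bis(benzyloxy)-2-(3,4,5-tris(benzyloxy)phenyl)-3-(triisopropylsilyloxy)chroman-8-yl]propan-1-ol
Product: 25 (2S,4R)-7-(benzyloxy)-2-[4-(benzyloxy)phenyl]-4-[(2R,3S)-5,7-bis(benzyloxy)-2-(3,4,5-tris(benzyloxy)phenyl)-3-(triisopropylsilyloxy)chroman-8-yl]chromane, via dilithio species 22 (not isolated), via aryne alkoxide 23 (not isolated), via lithioflavan 24 (not isolated)
Conditions: lithium 2,2,6,6-tetramethylpiperidide (3 equiv; from n-BuLi and 2,2,6,6-tetramethylpiperidine), THF, −78 → 0 °C; then H2O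
Reagents that add atoms: none
Why: Second intramolecular aryne etherification, the reaction type of step 7 with a proton as electrophile: alkoxide formation, lithiation of ring A between fluorine and benzyloxy, loss of lithium fluoride, 6-exo-dig attack of the alkoxide at C8a, and protonation of the C8 aryllithium on quench. The C2–O bond is never broken, so the (S) carbinol is retained as (2S), giving the 2,4-trans flavan without passing through a benzylic cation.

Step 12
Reactants: 25 (2S,4R)-7-(benzyloxy)-2-[4-(benzyloxy)phenyl]-4-[(2R,3S)-5,7-bis(benzyloxy)-2-(3,4,5-tris(benzyloxy)phenyl)-3-(triisopropylsilyloxy)chroman-8-yl]chromane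
Product: 26 (2R,3S)-5,7-bis(benzyloxy)-8-[(2S,4R)-7-(benzyloxy)-2-(4-(benzyloxy)phenyl)chroman-4-yl]-2-[3,4,5-tris(benzyloxy)phenyl]chroman-3-ol
Conditions: Bu4NF, THF, rt → 40 °C
Reagents that add atoms: none
Why: Fluoride-induced cleavage of the silyl ether; benzyl ethers and both pyran rings are inert to fluoride.

Step 13
Reactants: 26 (2R,3S)-5,7-bis(benzyloxy)-8-[(2S,4R)-7-(benzyloxy)-2-(4-(benzyloxy)phenyl)chroman-4-yl]-2-[3,4,5-tris(benzyloxy)phenyl]chroman-3-ol
Product: 27 (2R,3S)-8-[(2S,4R)-7-hydroxy-2-(4-hydroxyphenyl)chroman-4-yl]-2-(3,4,5-trihydroxyphenyl)chromane-3,5,7-triol (CNP0220331.3)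
Conditions: H2 (1 atm), Pd(OH)2/C, THF/MeOH, rt
Reagents that add atoms: none
Why: Hydrogenolysis of the seven benzyl ethers under neutral conditions, which avoids acid-induced opening of rings C and F. The O-benzyl ethers cleave faster than the cyclic benzylic C–O bonds, so the reaction is stopped at the calculated hydrogen uptake and the product is handled under inert gas.

## Compound list

1 | 5-fluororesorcinol | Oc1cc(O)cc(F)c1 | starting material
2 | 1-fluoro-3,5-bis(benzyloxy)benzene | Fc1cc(OCc2ccccc2)cc(OCc2ccccc2)c1 | intermediate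
3 | (S)-trityl glycidyl ether | C1O[C@@H]1COC(c1ccccc1)(c1ccccc1)c1ccccc1 | starting material
4 | [2-fluoro-4,6-bis(benzyloxy)phenyl]lithium | [Li]c1c(F)cc(OCc2ccccc2)cc1OCc1ccccc1 | intermediate
5 | (2S)-1-[2-fluoro-4,6-bis(benzyloxy)phenyl]-3-(trityloxy)propan-2-ol | Fc1cc(OCc2ccccc2)cc(OCc2ccccc2)c1C[C@H](O)COC(c1ccccc1)(c1ccccc1)c1ccccc1 | intermediate
6 | (2S)-1-[2-fluoro-4,6-bis(benzyloxy)phenyl]-2-(triisopropylsilyloxy)-3-(trityloxy)propane | Fc1cc(OCc2ccccc2)cc(OCc2ccccc2)c1C[C@H](O[Si](C(C)C)(C(C)C)C(C)C)COC(c1ccccc1)(c1ccccc1)c1ccccc1 | intermediate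
7 | (2S)-3-[2-fluoro-4,6-bis(benzyloxy)phenyl]-2-(triisopropylsilyloxy)propan-1-ol | Fc1cc(OCc2ccccc2)cc(OCc2ccccc2)c1C[C@H](O[Si](C(C)C)(C(C)C)C(C)C)CO | intermediate
8 | (2S)-3-[2-fluoro-4,6-bis(benzyloxy)phenyl]-2-(triisopropylsilyloxy)propanal | Fc1cc(OCc2ccccc2)cc(OCc2ccccc2)c1C[C@H](O[Si](C(C)C)(C(C)C)C(C)C)C=O | intermediate
9 | 5-bromo-1,2,3-tris(benzyloxy)benzene | Brc1cc(OCc2ccccc2)c(OCc2ccccc2)c(OCc2ccccc2)c1 | starting material
10 | [3,4,5-tris(benzyloxy)phenyl]magnesium bromide | Br[Mg]c1cc(OCc2ccccc2)c(OCc2ccccc2)c(OCc2ccccc2)c1 | intermediate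
11 | (1R,2S)-3-[2-fluoro-4,6-bis(benzyloxy)phenyl]-2-(triisopropylsilyloxy)-1-[3,4,5-tris(benzyloxy)phenyl]propan-1-ol | Fc1cc(OCc2ccccc2)cc(OCc2ccccc2)c1C[C@H](O[Si](C(C)C)(C(C)C)C(C)C)[C@H](O)c1cc(OCc2ccccc2)c(OCc2ccccc2)c(OCc2ccccc2)c1 | intermediate
12 | N,N-dimethylformamide | CN(C)C=O | starting material
13 | dilithio derivative of 11 (lithium alkoxide at C1; lithium on the ring carbon between fluorine and benzyloxy, the future C8') | [Li]c1c(F)c(C[C@H](O[Si](C(C)C)(C(C)C)C(C)C)[C@H](O[Li])c2cc(OCc3ccccc3)c(OCc3ccccc3)c(OCc3ccccc3)c2)c(OCc2ccccc2)cc1OCc1ccccc1 | intermediate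
14 | lithium alkoxide of the 3,5-bis(benzyloxy)aryne (triple bond between the future C8a' and C8') | [Li]O[C@H](c2cc(OCc3ccccc3)c(OCc3ccccc3)c(OCc3ccccc3)c2)[C@@H](O[Si](C(C)C)(C(C)C)C(C)C)CC1=C(OCc2ccccc2)C=C(OCc2ccccc2)C#C1 | intermediate
15 | [(2R,3S)-5,7-bis(benzyloxy)-2-(3,4,5-tris(benzyloxy)phenyl)-3-(triisopropylsilyloxy)chroman-8-yl]lithium | [Li]c1c(OCc5ccccc5)cc(OCc5ccccc5)c2c1O[C@H](c1cc(OCc5ccccc5)c(OCc5ccccc5)c(OCc5ccccc5)c1)[C@@H](O[Si](C(C)C)(C(C)C)C(C)C)C2 | intermediate
16 | (2R,3S)-5,7-bis(benzyloxy)-2-[3,4,5-tris(benzyloxy)phenyl]-3-(triisopropylsilyloxy)chromane-8-carbaldehyde | O=Cc1c(OCc5ccccc5)cc(OCc5ccccc5)c2c1O[C@H](c1cc(OCc5ccccc5)c(OCc5ccccc5)c(OCc5ccccc5)c1)[C@@H](O[Si](C(C)C)(C(C)C)C(C)C)C2 | intermediate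
17 | 4-(benzyloxy)acetophenone | CC(=O)c1ccc(OCc2ccccc2)cc1 | starting material
18 | (E)-1-[4-(benzyloxy)phenyl]-3-[(2R,3S)-5,7-bis(benzyloxy)-2-(3,4,5-tris(benzyloxy)phenyl)-3-(triisopropylsilyloxy)chroman-8-yl]prop-2-en-1-one | O=C(/C=C/c3c(OCc5ccccc5)cc(OCc5ccccc5)c4c3O[C@H](c3cc(OCc5ccccc5)c(OCc5ccccc5)c(OCc5ccccc5)c3)[C@@H](O[Si](C(C)C)(C(C)C)C(C)C)C4)c1ccc(OCc5ccccc5)cc1 | intermediate
19 | [4-(benzyloxy)-2-fluorophenyl]boronic acid | OB(O)c1ccc(OCc2ccccc2)cc1F | starting material
20 | (3S)-1-[4-(benzyloxy)phenyl]-3-[4-(benzyloxy)-2-fluorophenyl]-3-[(2R,3S)-5,7-bis(benzyloxy)-2-(3,4,5-tris(benzyloxy)phenyl)-3-(triisopropylsilyloxy)chroman-8-yl]propan-1-one | O=C(C[C@@H](c3c(OCc5ccccc5)cc(OCc5ccccc5)c4c3O[C@H](c3cc(OCc5ccccc5)c(OCc5ccccc5)c(OCc5ccccc5)c3)[C@@H](O[Si](C(C)C)(C(C)C)C(C)C)C4)c3ccc(OCc5ccccc5)cc3F)c1ccc(OCc5ccccc5)cc1 | intermediate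
21 | (1S,3S)-1-[4-(benzyloxy)phenyl]-3-[4-(benzyloxy)-2-fluorophenyl]-3-[(2R,3S)-5,7-bis(benzyloxy)-2-(3,4,5-tris(benzyloxy)phenyl)-3-(triisopropylsilyloxy)chroman-8-yl]propan-1-ol | O[C@@H](C[C@@H](c3c(OCc5ccccc5)cc(OCc5ccccc5)c4c3O[C@H](c3cc(OCc5ccccc5)c(OCc5ccccc5)c(OCc5ccccc5)c3)[C@@H](O[Si](C(C)C)(C(C)C)C(C)C)C4)c3ccc(OCc5ccccc5)cc3F)c1ccc(OCc5ccccc5)cc1 | intermediate
22 | dilithio derivative of 21 (lithium alkoxide at C1; lithium on the ring A carbon between fluorine and benzyloxy, the future C8) | [Li]O[C@@H](C[C@@H](c3c(OCc5ccccc5)cc(OCc5ccccc5)c4c3O[C@H](c3cc(OCc5ccccc5)c(OCc5ccccc5)c(OCc5ccccc5)c3)[C@@H](O[Si](C(C)C)(C(C)C)C(C)C)C4)c3ccc(OCc5ccccc5)c([Li])c3F)c1ccc(OCc5ccccc5)cc1 | intermediate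
23 | lithium alkoxide of the ring A aryne (triple bond between the future C8a and C8) | [Li]O[C@@H](C[C@@H](c3c(OCc5ccccc5)cc(OCc5ccccc5)c4c3O[C@H](c3cc(OCc5ccccc5)c(OCc5ccccc5)c(OCc5ccccc5)c3)[C@@H](O[Si](C(C)C)(C(C)C)C(C)C)C4)C3=CC=C(OCc5ccccc5)C#C3)c1ccc(OCc5ccccc5)cc1 | intermediate
24 | 8-lithio derivative of 25 | c5ccccc5COc1ccc([C@@H]2C[C@@H](c3c(OCc5ccccc5)cc(OCc5ccccc5)c4c3O[C@H](c3cc(OCc5ccccc5)c(OCc5ccccc5)c(OCc5ccccc5)c3)[C@@H](O[Si](C(C)C)(C(C)C)C(C)C)C4)c3ccc(OCc5ccccc5)c([Li])c3O2)cc1 | intermediate
25 | (2S,4R)-7-(benzyloxy)-2-[4-(benzyloxy)phenyl]-4-[(2R,3S)-5,7-bis(benzyloxy)-2-(3,4,5-tris(benzyloxy)phenyl)-3-(triisopropylsilyloxy)chroman-8-yl]chromane | c5ccccc5COc1ccc([C@@H]2C[C@@H](c3c(OCc5ccccc5)cc(OCc5ccccc5)c4c3O[C@H](c3cc(OCc5ccccc5)c(OCc5ccccc5)c(OCc5ccccc5)c3)[C@@H](O[Si](C(C)C)(C(C)C)C(C)C)C4)c3ccc(OCc5ccccc5)cc3O2)cc1 | intermediate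
26 | (2R,3S)-5,7-bis(benzyloxy)-8-[(2S,4R)-7-(benzyloxy)-2-(4-(benzyloxy)phenyl)chroman-4-yl]-2-[3,4,5-tris(benzyloxy)phenyl]chroman-3-ol | c5ccccc5COc1ccc([C@@H]2C[C@@H](c3c(OCc5ccccc5)cc(OCc5ccccc5)c4c3O[C@H](c3cc(OCc5ccccc5)c(OCc5ccccc5)c(OCc5ccccc5)c3)[C@@H](O)C4)c3ccc(OCc5ccccc5)cc3O2)cc1 | intermediate
27 | (2R,3S)-8-[(2S,4R)-7-hydroxy-2-(4-hydroxyphenyl)chroman-4-yl]-2-(3,4,5-trihydroxyphenyl)chromane-3,5,7-triol | Oc1ccc([C@@H]2C[C@@H](c3c(O)cc(O)c4c3O[C@H](c3cc(O)c(O)c(O)c3)[C@@H](O)C4)c3ccc(O)cc3O2)cc1 | target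

## Step count and risk

Total: 13 steps. Longest linear sequence: 13 steps (1 → 27); 3, 9, 12, 17 and 19 enter as purchased components.

**Step 7 (key step).** Several processes could divert it. The alkoxide could displace fluoride directly without aryne formation, which leaves no carbanion on C8'. The C8' aryllithium could be protonated by the liberated amine before formylation, after which re-lithiation would lose the C6'/C8' distinction. Benzylic positions of the ethers could be metalated, with rearrangement. The aryne could be trapped intermolecularly.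
Fallback, from 11 back to 16 by known stepwise chemistry: the potassium alkoxide of 11 (KH, DMF, 0 °C → rt) closes ring F by addition–elimination at the aryl fluoride to give (2R,3S)-5,7-bis(benzyloxy)-2-[3,4,5-tris(benzyloxy)phenyl]-3-(triisopropylsilyloxy)chromane F1. Electrophilic bromination with N-bromosuccinimide at low temperature, which in 5,7-dialkoxyflavans favours C8, gives the 8-bromide F2. Bromine–lithium exchange with n-BuLi at −78 °C regenerates 15, and 12 then gives 16.

**Step 9.** Insertion into the crowded, electron-rich β-aryl enone may be slow, so that protodeboronation of 19 outruns addition, and the face selectivity on this substrate is not secured.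
Fallback, from 16 back to 20 by auxiliary control: Horner–Wadsworth–Emmons olefination of 16 with diethyl {2-oxo-2-[(4S)-2-oxo-4-phenyl-1,3-oxazolidin-3-yl]ethyl}phosphonate (LiCl, i-Pr2NEt, MeCN) gives the enoyl imide F3. [4-(Benzyloxy)-2-fluorophenyl]magnesium bromide F4 (from 4-(benzyloxy)-1-bromo-2-fluorobenzene and Mg) is added with CuBr·SMe2 at −40 °C. In the magnesium-chelated s-cis conformer the (4S)-phenyl group should shield its own face and direct the aryl group to the required one, giving adduct F5. Transamination with N,O-dimethylhydroxylamine hydrochloride and AlMe3 gives the Weinreb amide F6, and 4-(benzyloxy)phenylmagnesium bromide then returns to 20.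

**Step 11.** On this advanced intermediate the strong amide base may metalate elsewhere (benzylic ether positions of rings C and F, C4–H), or the ring A aryne may be consumed before the hindered alkoxide reaches it.
Fallback, from 18 back to 25 without any aryl fluoride displacement: 3-(benzyloxy)phenol is brominated ortho to the hydroxyl (N-bromosuccinimide, catalytic i-Pr2NH, CH2Cl2) to 5-(benzyloxy)-2-bromophenol F7. Allylation (allyl bromide, K2CO3) gives 2-(allyloxy)-4-(benzyloxy)-1-bromobenzene F8. Bromine–lithium exchange and borylation (n-BuLi, B(OiPr)3, −78 °C; aqueous acid) give [2-(allyloxy)-4-(benzyloxy)phenyl]boronic acid F9. The 1,4-addition of F9 to 18 under the conditions of step 9 gives the (3R)-ketone F10. (S)-2-Methyl-CBS-oxazaborolidine with catecholborane at −78 °C, which spares the allyl group, gives the (1R,3R)-alcohol F11. Zerovalent palladium (Pd(PPh3)4, morpholine) removes the allyl group to give the phenol F12. Mitsunobu closure (PPh3, diisopropyl azodicarboxylate, toluene, 0 °C) forms C2–O1 with inversion and gives 25.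

**Step 6.** Facial selectivity may be poor if magnesium partly coordinates the silyloxy oxygen or if Felkin–Anh control is weak, giving a mixture of C1 epimers that is hard to separate.
Fallback, from 8 back to 11 by reagent control: the unselective adduct mixture from 8 and 10 is oxidised (Dess–Martin periodinane) to the ketone (2S)-3-[2-fluoro-4,6-bis(benzyloxy)phenyl]-2-(triisopropylsilyloxy)-1-[3,4,5-tris(benzyloxy)phenyl]propan-1-one F13. Reduction with (R)-2-methyl-CBS-oxazaborolidine and BH3·SMe2 then sets the (1R) carbinol and returns to 11.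

**Step 2.** Metalation may occur between the two benzyloxy groups instead of next to fluorine, the ortho-fluoroaryllithium may lose lithium fluoride before it meets the epoxide, or BF3 may start to cleave the trityl ether.
Fallback, from 2 back to 4 with the metalation site fixed by a halogen: bromination of 2 with N-bromosuccinimide (MeCN, 0 °C), para to one benzyloxy group and next to fluorine, gives 2-bromo-1-fluoro-3,5-bis(benzyloxy)benzene F14, which is purified by crystallisation. Bromine–lithium exchange (n-BuLi, THF, −78 °C) gives 4, and the route continues to 5.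

## Further compounds

F1 | step 7 | (2R,3S)-5,7-bis(benzyloxy)-2-[3,4,5-tris(benzyloxy)phenyl]-3-(triisopropylsilyloxy)chromane | c1c(OCc5ccccc5)cc(OCc5ccccc5)c2c1O[C@H](c1cc(OCc5ccccc5)c(OCc5ccccc5)c(OCc5ccccc5)c1)[C@@H](O[Si](C(C)C)(C(C)C)C(C)C)C2
F2 | step 7 | (2R,3S)-8-bromo-5,7-bis(benzyloxy)-2-[3,4,5-tris(benzyloxy)phenyl]-3-(triisopropylsilyloxy)chromane | Brc1c(OCc5ccccc5)cc(OCc5ccccc5)c2c1O[C@H](c1cc(OCc5ccccc5)c(OCc5ccccc5)c(OCc5ccccc5)c1)[C@@H](O[Si](C(C)C)(C(C)C)C(C)C)C2
F3 | step 9 | (4S)-3-[(2E)-3-{(2R,3S)-5,7-bis(benzyloxy)-2-[3,4,5-tris(benzyloxy)phenyl]-3-(triisopropylsilyloxy)chroman-8-yl}prop-2-enoyl]-4-phenyl-1,3-oxazolidin-2-one | O=C(/C=C/c3c(OCc5ccccc5)cc(OCc5ccccc5)c4c3O[C@H](c3cc(OCc5ccccc5)c(OCc5ccccc5)c(OCc5ccccc5)c3)[C@@H](O[Si](C(C)C)(C(C)C)C(C)C)C4)N1[C@@H](c2ccccc2)COC1=O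
F4 | step 9 | [4-(benzyloxy)-2-fluorophenyl]magnesium bromide | Br[Mg]c1ccc(OCc2ccccc2)cc1F
F5 | step 9 | (4S)-3-[(3S)-3-[4-(benzyloxy)-2-fluorophenyl]-3-{(2R,3S)-5,7-bis(benzyloxy)-2-[3,4,5-tris(benzyloxy)phenyl]-3-(triisopropylsilyloxy)chroman-8-yl}propanoyl]-4-phenyl-1,3-oxazolidin-2-one | O=C(C[C@@H](c3c(OCc5ccccc5)cc(OCc5ccccc5)c4c3O[C@H](c3cc(OCc5ccccc5)c(OCc5ccccc5)c(OCc5ccccc5)c3)[C@@H](O[Si](C(C)C)(C(C)C)C(C)C)C4)c3ccc(OCc5ccccc5)cc3F)N1[C@@H](c2ccccc2)COC1=O
F6 | step 9 | (3S)-3-[4-(benzyloxy)-2-fluorophenyl]-3-{(2R,3S)-5,7-bis(benzyloxy)-2-[3,4,5-tris(benzyloxy)phenyl]-3-(triisopropylsilyloxy)chroman-8-yl}-N-methoxy-N-methylpropanamide | CON(C)C(=O)C[C@@H](c3c(OCc5ccccc5)cc(OCc5ccccc5)c4c3O[C@H](c3cc(OCc5ccccc5)c(OCc5ccccc5)c(OCc5ccccc5)c3)[C@@H](O[Si](C(C)C)(C(C)C)C(C)C)C4)c3ccc(OCc5ccccc5)cc3F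
F7 | step 11 | 5-(benzyloxy)-2-bromophenol | Oc1cc(OCc2ccccc2)ccc1Br
F8 | step 11 | 2-(allyloxy)-4-(benzyloxy)-1-bromobenzene | C=CCOc1cc(OCc2ccccc2)ccc1Br
F9 | step 11 | [2-(allyloxy)-4-(benzyloxy)phenyl]boronic acid | C=CCOc1cc(OCc2ccccc2)ccc1B(O)O
F10 | step 11 | (3R)-3-[2-(allyloxy)-4-(benzyloxy)phenyl]-1-[4-(benzyloxy)phenyl]-3-{(2R,3S)-5,7-bis(benzyloxy)-2-[3,4,5-tris(benzyloxy)phenyl]-3-(triisopropylsilyloxy)chroman-8-yl}propan-1-one | O=C(C[C@@H](c3c(OCc5ccccc5)cc(OCc5ccccc5)c4c3O[C@H](c3cc(OCc5ccccc5)c(OCc5ccccc5)c(OCc5ccccc5)c3)[C@@H](O[Si](C(C)C)(C(C)C)C(C)C)C4)c3ccc(OCc5ccccc5)cc3OCC=C)c1ccc(OCc5ccccc5)cc1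
F11 | step 11 | (1R,3R)-3-[2-(allyloxy)-4-(benzyloxy)phenyl]-1-[4-(benzyloxy)phenyl]-3-{(2R,3S)-5,7-bis(benzyloxy)-2-[3,4,5-tris(benzyloxy)phenyl]-3-(triisopropylsilyloxy)chroman-8-yl}propan-1-ol | O[C@H](C[C@@H](c3c(OCc5ccccc5)cc(OCc5ccccc5)c4c3O[C@H](c3cc(OCc5ccccc5)c(OCc5ccccc5)c(OCc5ccccc5)c3)[C@@H](O[Si](C(C)C)(C(C)C)C(C)C)C4)c3ccc(OCc5ccccc5)cc3OCC=C)c1ccc(OCc5ccccc5)cc1
F12 | step 11 | (1R,3R)-3-[4-(benzyloxy)-2-hydroxyphenyl]-1-[4-(benzyloxy)phenyl]-3-{(2R,3S)-5,7-bis(benzyloxy)-2-[3,4,5-tris(benzyloxy)phenyl]-3-(triisopropylsilyloxy)chroman-8-yl}propan-1-ol | O[C@H](C[C@@H](c3c(OCc5ccccc5)cc(OCc5ccccc5)c4c3O[C@H](c3cc(OCc5ccccc5)c(OCc5ccccc5)c(OCc5ccccc5)c3)[C@@H](O[Si](C(C)C)(C(C)C)C(C)C)C4)c3ccc(OCc5ccccc5)cc3O)c1ccc(OCc5ccccc5)cc1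
F13 | step 6 | (2S)-3-[2-fluoro-4,6-bis(benzyloxy)phenyl]-2-(triisopropylsilyloxy)-1-[3,4,5-tris(benzyloxy)phenyl]propan-1-one | Fc1cc(OCc2ccccc2)cc(OCc2ccccc2)c1C[C@H](O[Si](C(C)C)(C(C)C)C(C)C)C(=O)c1cc(OCc2ccccc2)c(OCc2ccccc2)c(OCc2ccccc2)c1
F14 | step 2 | 2-bromo-1-fluoro-3,5-bis(benzyloxy)benzene | Fc1cc(OCc2ccccc2)cc(OCc2ccccc2)c1Br
A1 | alternative 1 | hepta-O-benzyl flav-3'-ene (3',4'-didehydro-3'-deoxy) form of the target | c5ccccc5COc1ccc([C@@H]2C[C@@H](c3c(OCc5ccccc5)cc(OCc5ccccc5)c4c3O[C@H](c3cc(OCc5ccccc5)c(OCc5ccccc5)c(OCc5ccccc5)c3)C=C4)c3ccc(OCc5ccccc5)cc3O2)cc1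
A2 | alternative 1 | metathesis diene: hepta-O-benzyl compound with vinyl on C4a' and the 1-[3,4,5-tris(benzyloxy)phenyl]allyl ether on the C8a' oxygen | c5ccccc5COc1ccc([C@@H]2C[C@@H](c3c(OCc5ccccc5)cc(OCc5ccccc5)c(C=C)c3O[C@H](c3cc(OCc5ccccc5)c(OCc5ccccc5)c(OCc5ccccc5)c3)C=C)c3ccc(OCc5ccccc5)cc3O2)cc1
A3 | alternative 2 | (4R)-7-benzyloxy-4-(hexa-O-benzylgallocatechin-8'-yl)chroman-2-ol, anomeric mixture | OC2C[C@@H](c3c(OCc5ccccc5)cc(OCc5ccccc5)c4c3O[C@H](c3cc(OCc5ccccc5)c(OCc5ccccc5)c(OCc5ccccc5)c3)[C@@H](OCc5ccccc5)C4)c3ccc(OCc5ccccc5)cc3O2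
A4 | alternative 2 | (E)-3-(hexa-O-benzylgallocatechin-8'-yl)prop-2-enal | O=C/C=C/c1c(OCc5ccccc5)cc(OCc5ccccc5)c2c1O[C@H](c1cc(OCc5ccccc5)c(OCc5ccccc5)c(OCc5ccccc5)c1)[C@@H](OCc5ccccc5)C2
A5 | alternative 2 | 3-(benzyloxy)phenol | Oc1cccc(OCc2ccccc2)c1
A6 | alternative 2 | (+)-gallocatechin | c1c(O)cc(O)c2c1O[C@H](c1cc(O)c(O)c(O)c1)[C@@H](O)C2
A7 | alternative 3 | hepta-O-benzyl target 3'-formate | c5ccccc5COc1ccc([C@@H]2C[C@@H](c3c(OCc5ccccc5)cc(OCc5ccccc5)c4c3O[C@H](c3cc(OCc5ccccc5)c(OCc5ccccc5)c(OCc5ccccc5)c3)[C@@H](OC=O)C4)c3ccc(OCc5ccccc5)cc3O2)cc1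
A8 | alternative 3 | hepta-O-benzyl (1S,2S)-diol with free C8a' phenol (ring F open at O1'–C2') | c5ccccc5COc1ccc([C@@H]2C[C@@H](c3c(OCc5ccccc5)cc(OCc5ccccc5)c(C[C@H](O)[C@@H](O)c4cc(OCc5ccccc5)c(OCc5ccccc5)c(OCc5ccccc5)c4)c3O)c3ccc(OCc5ccccc5)cc3O2)cc1
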